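# Proposed total synthesis of CNP0227775.1 (compound 10)

## Analysis of the target

Compound 10 is a 1,4-benzodioxane neolignan made of two C6–C3 units. Ring A is the benzo ring (C4a, C5–C8, C8a) with OMe at C5 and an (E)-prop-1-enyl group at C7, ring B is the dihydrodioxine ring O1–C2–C3–O4–C4a–C8a, and ring C is the 4-hydroxy-3,5-dimethoxyphenyl group on C2. The only stereocentres are the neighbours C2 (R, bears ring C) and C3 (R, bears the methyl group); they are trans, so both substituents sit pseudo-equatorial on the half-chair of ring B, which is also the more stable arrangement. The two centres are not of equal rank: C2 is a benzylic aryl ether carbon para to the free phenol of ring C, so the C2–O1 bond can open reversibly to a p-quinone methide and C2 can always be re-set from C3, whereas C3 has no such escape and carries all the absolute information. A second, constitutional problem is that ring A is unsymmetrical: O4, flanked by the C5 methoxy group and para to C7, must bind the methyl-bearing C3, and O1 must bind the benzylic C2. Sensitive groups are the oxidisable 2,6-dimethoxyphenol, the acid- and base-labile C2–O1 bond, and the styrene-type propenyl group, which tolerates neither hydrogenation nor strong electrophiles. The feature that invites the strategy is the O1–C2–C3–O4 edge of ring B: together with C4a and C8a of ring A it is the formal [4+2] adduct of the O=C–C=O unit of an o-quinone and the Cα=Cβ bond of an (E)-propenylphenol, and the E geometry maps directly onto the trans C2/C3 relation. The 4-OH of ring C is both a hydrogen-bond handle for a chiral acid and the switch that makes the closure at C2 self-correcting.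

## Retrosynthetic reasoning

**Disconnection 1, 10 to 8 and 9 (bond from C7 of ring A to the propenyl group).** The propenyl group on ring A is cut first because it is the same functional group as the alkene that must react in the key step. Left in place it would compete as a second nucleophilic styrene, and on an o-quinone it would open a tautomerisation path to a quinone methide. A bromine atom at C7 of 8 stands in for it. In quinone 6 the bromine blocks C5 and adds to the polarisation that decides the regiochemistry. Later it is the handle for a stereoretentive sp2–sp2 coupling with the commercial E-boronate 9. The forward reaction has to keep the E geometry and must not harm the free phenol or the C2–O1 bond.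

**Disconnection 2, 8 to 6 and 5 through 7 (O4–C3 and O1–C2, all of ring B).** Both alkyl C–O bonds of ring B are cut at once.
- Cutting only one of them leaves an acyclic ether that needs its own source of chirality and a protecting-group scheme to tell the two phenolic oxygens apart.
- Cutting the aryl–oxygen bonds instead would call for a chiral diol and a regiodefined dihaloarene.
- The double cut leads to two flat, achiral partners, o-quinone 6 and propenylphenol 5, each one or two steps from commercial material. It removes every protecting group from the plan.
- The forward reaction must form O4–C3 first, under the control of a chiral phosphoric acid, to give p-quinone methide 7. It then closes O1–C2 under the control of C3.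
- It needs addition at the two oxygens of 6 rather than at its ring carbons, the correct orientation (Cβ of 5 to the oxygen next to the methoxy group), and one alkene face.

**Disconnection 3, 6 to 3, and 3 to 1 through 2 (redox level, then exchange of C–C for C–O at the future C8a).** Quinone 6 is the dehydrogenated form of catechol 3 and is made just before use with a heterogeneous oxidant that can be filtered off, so that no oxidant meets 5. Catechol 3 is traced to the commercial salicylaldehyde 1 by a Dakin oxidation through formate 2. The formyl carbon of 1 marks the place of the future O1, and the bromine already sits para to the future O4, so no regiochemical question arises in building ring A.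

**Disconnection 4, 5 to 4 (position of the double bond).** The E-propenylphenol 5 is the conjugated isomer of the commercial allylphenol 4. A catalytic isomerisation under thermodynamic control gives the E alkene without adding or removing an atom.

## Alternatives that were turned down

**Alternative 1:** the textbook route, in which the two C–O bonds are made one after the other from a dihydroxylated side chain.
- Disconnection: O4–C3 by substitution with inversion, then O1–C2 by acid-mediated closure.
- Forward: benzyl ether A1 of 5 undergoes Sharpless asymmetric dihydroxylation with the dihydroquinine-derived ligand to give diol A2. After temporary masking of the benzylic hydroxyl, Mitsunobu etherification with 1 gives ether A3. Dakin oxidation, closure and debenzylation follow.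
- Turned down: the two secondary hydroxyls of A2 have to be told apart, which costs extra steps. The benzylic stereocentre bought by the dihydroxylation is erased again in the ionising closure. Hydrogenolytic debenzylation collides with the aryl bromide, the benzylic ether and any propenyl group. No single step makes more than one bond, so the route is about twice as long.

**Alternative 2:** ring B first, ring C later.
- Disconnection: the C2–aryl bond together with both C–O bonds.
- Forward key step: a cinchona-alkaloid-catalysed enantioselective [4+2] addition of 6 to a C3 ketene enolate gives lactone A4. An aryl-metal reagent is then added to the lactone carbonyl and the resulting hemiketal is deoxygenated.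
- Turned down: the key step sets only C3 and builds a ring whose aryl ester is the best leaving group in the molecule, so the aryl nucleophile opens ring B again and can add twice. The deoxygenation passes through an oxocarbenium ion at C2 that can lose the proton at C3, which endangers the one stereocentre that cannot be repaired. The risk of handling 6 remains, while three or four more steps are needed and less is gained per step.

**Alternative 3:** a flat heterocycle, then hydrogen.
- Disconnection: the C2–H and C3–H bonds.
- Forward key step: asymmetric hydrogenation of the achiral 1,4-benzodioxine A5 gives the cis compound A6, which is then epimerised at C2 through 7 to 8.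
- Turned down: A5 holds a tetrasubstituted, doubly oxygenated alkene, the hardest class for asymmetric hydrogenation. Syn addition can only give the wrong relative configuration, so an extra inversion is built in. Making A5 needs a regiodefined α-aryloxy ketone, that is, most of the steps of Alternative 1. Reducing conditions also restrict the handling of the C–Br bond and the propenyl group.

Key step: step 4

Assumption: the sense of induction of the chiral acid cannot be derived from first principles; the enantiomer of TRIP that favours the (2R,3R) series is to be used.

## Route

Step 1
Reactants: 1 5-bromo-2-hydroxy-3-methoxybenzaldehyde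
Product: 3 5-bromo-3-methoxybenzene-1,2-diol, via aryl formate 2 (not isolated)
Conditions: 30% aq H2O2 (1.2 equiv), NaOH (1.05 equiv), THF/H2O, 0 °C to rt, N2; then 1 M HCl
Reagents that add atoms: hydrogen peroxide, OO
Why: Dakin oxidation: hydroperoxide adds to the aldehyde, the electron-rich aryl group migrates to oxygen to give formate 2, and hydroxide cleaves it in the flask. The ortho-hydroxyl makes 1 an ideal substrate, the carbon that bore the formyl group becomes the carbon of the future O1, and the aryl bromide and methyl ether are inert.

Step 2
Reactants: 4 4-allyl-2,6-dimethoxyphenol
Product: 5 2,6-dimethoxy-4-[(E)-prop-1-en-1-yl]phenol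
Conditions: RuHCl(CO)(PPh3)3 (0.5 mol %), toluene, 80 °C, Ar
Reagents that add atoms: none
Why: Ruthenium hydride catalysed alkene isomerisation (hydrometalation and β-hydride elimination) moves the double bond into conjugation with the arene. The E isomer is favoured thermodynamically and the free phenol is tolerated.

Step 3
Reactants: 3 5-bromo-3-methoxybenzene-1,2-diol
Product: 6 5-bromo-3-methoxycyclohexa-3,5-diene-1,2-dione
Conditions: Ag2O (2.5 equiv), Na2SO4, CH2Cl2, −20 °C, dark, 20 min; cold filtration through Celite under Ar, solution used at once
Reagents that add atoms: none
Why: Two-electron dehydrogenation of a catechol to the o-quinone with silver oxide is a classical reaction. The oxidant and the silver formed are insoluble and are filtered off, so no oxidant reaches 5 in the next step. Drying agent and low temperature should suppress hydration and dimerisation.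

Step 4
Reactants: 6 5-bromo-3-methoxycyclohexa-3,5-diene-1,2-dione; 5 2,6-dimethoxy-4-[(E)-prop-1-en-1-yl]phenol
Product: 8 4-[(2R,3R)-7-bromo-5-methoxy-3-methyl-2,3-dihydro-1,4-benzodioxin-2-yl]-2,6-dimethoxyphenol, via p-quinone methide 7 (not isolated)
Conditions: TRIP [3,3′-bis(2,4,6-triisopropylphenyl)-1,1′-binaphthyl-2,2′-diyl hydrogen phosphate, 10 mol %; the enantiomer that gives (2R,3R)-8], 5 (1.3 equiv), 4 Å MS, CH2Cl2/toluene 1:1, −40 °C, 6 added over 4 h, dark, Ar; then 23 °C, 2 h
Reagents that add atoms: none
Why: Proposed new method: the phosphoric acid is meant to bind both partners at once, its P=O oxygen accepting a hydrogen bond from the 4-OH of 5 and its P–OH donating one to the more basic carbonyl oxygen of 6 (that on C1, the end of the vinylogous ester MeO–C3=C4–C5=C6–C1=O), so that the nucleophilic Cβ of 5 attacks the oxygen of the cross-conjugated C2 carbonyl, ring A aromatises in the same event and p-quinone methide 7 results. The new phenol O1–H of 7 then adds to the exocyclic carbon of the quinone methide in a 6-exo-trig oxa-1,6-addition that closes ring B, and a concerted but very asynchronous inverse-electron-demand hetero-Diels–Alder path would give the same product. The closest known reaction types are the thermal [4+2] addition of o-quinones as O=C–C=O heterodienes to styrenes and enol ethers, the alkaloid-catalysed enantioselective [4+2] addition of o-quinones to ketene enolates, and the chiral-phosphoric-acid-catalysed formal [3+2] additions of hydroxystyrenes to quinone derivatives that pass through quinone methides; what is new is the enantioselective O,O-addition to a propenylphenol. C3 is set in the irreversible first C–O bond formation by the catalyst, which has to expose the Re face of Cβ. C2 is controlled by C3: closure through a half-chair with the methyl and aryl groups pseudo-equatorial gives the trans isomer, and because the 4-hydroxyaryl group keeps the C2–O1 bond reversible under the acid, any cis isomer is funnelled to the same (2R,3R) product during the final warming. Regioselectivity (Cβ to the oxygen on C2 of 6, the future O4) rests on the polarisation just described, which the 3-OMe and 5-Br donors both reinforce. Periselectivity rests on the OMe and Br groups that block C3 and C5 of the quinone and on the fact that only attack at oxygen gains the aromaticity of ring A in the first bond-forming event. Slow addition of 6 at low temperature keeps its concentration small, so that dimerisation, hydrogen-atom transfer from 5 and the uncatalysed racemic addition should stay behind the catalysed path.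

Step 5
Reactants: 8 4-[(2R,3R)-7-bromo-5-methoxy-3-methyl-2,3-dihydro-1,4-benzodioxin-2-yl]-2,6-dimethoxyphenol; 9 4,4,5,5-tetramethyl-2-[(E)-prop-1-en-1-yl]-1,3,2-dioxaborolane
Product: 10 4-[(2R,3R)-5-methoxy-3-methyl-7-[(E)-prop-1-en-1-yl]-2,3-dihydro-1,4-benzodioxin-2-yl]-2,6-dimethoxyphenol
Conditions: Pd(OAc)2 (3 mol %), SPhos (6 mol %), K3PO4 (3 equiv), THF/H2O 10:1, 45 °C, Ar
Reagents that add atoms: none
Why: Suzuki–Miyaura coupling: zerovalent palladium formed in the flask inserts into the C7–Br bond, the propenyl group is transferred with retention of the E geometry, and reductive elimination gives 10. C2 and C3 take no part; should the phenoxide open the C2–O1 bond reversibly, re-closure returns the more stable trans isomer.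

## Compound list

1 | 5-bromo-2-hydroxy-3-methoxybenzaldehyde | O=Cc1cc(Br)cc(OC)c1O | starting material
2 | 5-bromo-2-hydroxy-3-methoxyphenyl formate | O=COc1cc(Br)cc(OC)c1O | intermediate
3 | 5-bromo-3-methoxybenzene-1,2-diol | Oc1cc(Br)cc(OC)c1O | intermediate
4 | 4-allyl-2,6-dimethoxyphenol | C=CCc1cc(OC)c(O)c(OC)c1 | starting material
5 | 2,6-dimethoxy-4-[(E)-prop-1-en-1-yl]phenol | C/C=C/c1cc(OC)c(O)c(OC)c1 | intermediate
6 | 5-bromo-3-methoxycyclohexa-3,5-diene-1,2-dione | COC1=CC(Br)=CC(=O)C1=O | intermediate
7 | 4-[(2R)-2-(4-bromo-2-hydroxy-6-methoxyphenoxy)propylidene]-2,6-dimethoxycyclohexa-2,5-dien-1-one | COC1=CC(=C[C@@H](C)Oc2c(O)cc(Br)cc2OC)C=C(OC)C1=O | intermediate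
8 | 4-[(2R,3R)-7-bromo-5-methoxy-3-methyl-2,3-dihydro-1,4-benzodioxin-2-yl]-2,6-dimethoxyphenol | Brc1cc(OC)c2c(c1)O[C@H](c1cc(OC)c(O)c(OC)c1)[C@@H](C)O2 | intermediate
9 | 4,4,5,5-tetramethyl-2-[(E)-prop-1-en-1-yl]-1,3,2-dioxaborolane | C/C=C/B1OC(C)(C)C(C)(C)O1 | starting material
10 | 4-[(2R,3R)-5-methoxy-3-methyl-7-[(E)-prop-1-en-1-yl]-2,3-dihydro-1,4-benzodioxin-2-yl]-2,6-dimethoxyphenol | C/C=C/c1cc(OC)c2c(c1)O[C@H](c1cc(OC)c(O)c(OC)c1)[C@@H](C)O2 | target

## Step count and risk

Total step count: 5. Longest linear sequence: 4 (steps 1, 3, 4, 5). No protecting group is used.

**Step 4 (key step, proposed new method).** Four things are most likely to go wrong: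
- Carbon–carbon bond formation at the open ring carbon C6 of the quinone (a [3+2] mode), or Diels–Alder addition across C3/C6, instead of addition at the two oxygens.
- Hydrogen-atom or electron transfer between the two partners, which opens an uncatalysed radical coupling channel and erodes the enantiomeric purity.
- Weak facial discrimination, because the hydrogen-bond handle lies far from Cβ.
- Leakage of the regiochemistry, because the oxygen to be attacked is the more hindered one.

The fallback uses only known chemistry, sets out from 1 and comes back to the route at 7 and hence at 8. The only free hydroxyl of 1 is the future O4. It is etherified under Mitsunobu conditions (PPh3, DIAD, THF) with (2S)-2-hydroxy-N-methoxy-N-methylpropanamide F1, made from ethyl (S)-lactate with MeNHOMe·HCl and iPrMgCl. The reaction goes with inversion and gives the (R)-configured aryl ether F2, so regiochemistry and C3 are both fixed without ambiguity. Baeyer–Villiger oxidation of the formyl group with mCPBA gives aryl formate F3, and brief methanolysis (catalytic K2CO3, MeOH, 0 °C) frees the future O1 in phenol F4. Silyl ether F5, from commercial 4-bromo-2,6-dimethoxyphenol with TBSCl and imidazole, is lithiated with nBuLi at −78 °C. It is then added to F4 that has first been deprotonated with iPrMgCl, and this gives ketone F6 on acidic quench. NaBH4 in MeOH gives alcohol F7 as a mixture of epimers at the carbinol carbon, which does not matter. TBAF buffered with AcOH gives the p-hydroxybenzyl alcohol F8. Catalytic TsOH in CH2Cl2 dehydrates F8 to the same p-quinone methide 7, which closes stereoconvergently to 8.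

**Step 3.** Self-Diels–Alder dimerisation, hydration or further oxidation of the quinone during filtration and transfer may starve the key step of heterodiene or feed it with acidic decomposition products that catalyse a racemic background reaction. The fallback sets out from 3 and 5 and comes back at 8, and it prepares no quinone at all. Compounds 3 and 5 are co-oxidised in one flask with Ag2O in benzene/acetone, the biomimetic one-electron cross-coupling of the phenoxyl radical of 5 at Cβ with the oxygen-centred radical of 3. This passes through 7 together with its mirror image F9, and gives the trans product as 8 together with its mirror image F10. The two are separated by preparative chromatography on a chiral stationary phase. The price is the loss of half the material and a weaker hold on the regiochemistry.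

**Step 5.** The base turns ring C into its phenoxide, which can expel O1 and open ring B. Loss of the C3 proton from the open quinone methide, or addition of water to it, would then drain material. Protodeboronation of 9 and slow oxidative addition into the electron-rich C–Br bond are further concerns. The fallback sets out from 8 and comes back at 10, avoids base altogether, and sets the alkene geometry by equilibration rather than by stereoretentive transfer. Stille coupling of 8 with allyltributylstannane (Pd(PPh3)4, toluene, 90 °C) gives the allyl compound F11. Its double bond is then moved into conjugation with RuHCl(CO)(PPh3)3 in toluene at 80 °C, as in step 2.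

## Further compounds

F1 | step 4 | (2S)-2-hydroxy-N-methoxy-N-methylpropanamide | C[C@H](O)C(=O)N(C)OC
F2 | step 4 | (2R)-2-(4-bromo-2-formyl-6-methoxyphenoxy)-N-methoxy-N-methylpropanamide | C[C@@H](Oc1c(C=O)cc(Br)cc1OC)C(=O)N(C)OC
F3 | step 4 | (2R)-2-[4-bromo-2-(formyloxy)-6-methoxyphenoxy]-N-methoxy-N-methylpropanamide | C[C@@H](Oc1c(OC=O)cc(Br)cc1OC)C(=O)N(C)OC
F4 | step 4 | (2R)-2-(4-bromo-2-hydroxy-6-methoxyphenoxy)-N-methoxy-N-methylpropanamide | C[C@@H](Oc1c(O)cc(Br)cc1OC)C(=O)N(C)OC
F5 | step 4 | (4-bromo-2,6-dimethoxyphenoxy)(tert-butyl)dimethylsilane | COc1cc(Br)cc(OC)c1O[Si](C)(C)C(C)(C)C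
F6 | step 4 | (2R)-2-(4-bromo-2-hydroxy-6-methoxyphenoxy)-1-{4-[(tert-butyldimethylsilyl)oxy]-3,5-dimethoxyphenyl}propan-1-one | C[C@@H](Oc1c(O)cc(Br)cc1OC)C(=O)c1cc(OC)c(O[Si](C)(C)C(C)(C)C)c(OC)c1
F7 | step 4 | (2R)-2-(4-bromo-2-hydroxy-6-methoxyphenoxy)-1-{4-[(tert-butyldimethylsilyl)oxy]-3,5-dimethoxyphenyl}propan-1-ol, mixture of C1 epimers | C[C@@H](Oc1c(O)cc(Br)cc1OC)C(O)c1cc(OC)c(O[Si](C)(C)C(C)(C)C)c(OC)c1
F8 | step 4 | 4-[(2R)-2-(4-bromo-2-hydroxy-6-methoxyphenoxy)-1-hydroxypropyl]-2,6-dimethoxyphenol, mixture of C1 epimers | C[C@@H](Oc1c(O)cc(Br)cc1OC)C(O)c1cc(OC)c(O)c(OC)c1
F9 | step 3 | 4-[(2S)-2-(4-bromo-2-hydroxy-6-methoxyphenoxy)propylidene]-2,6-dimethoxycyclohexa-2,5-dien-1-one | COC1=CC(=C[C@H](C)Oc2c(O)cc(Br)cc2OC)C=C(OC)C1=O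
F10 | step 3 | 4-[(2S,3S)-7-bromo-5-methoxy-3-methyl-2,3-dihydro-1,4-benzodioxin-2-yl]-2,6-dimethoxyphenol | Brc1cc(OC)c2c(c1)O[C@@H](c1cc(OC)c(O)c(OC)c1)[C@H](C)O2
F11 | step 5 | 4-[(2R,3R)-7-allyl-5-methoxy-3-methyl-2,3-dihydro-1,4-benzodioxin-2-yl]-2,6-dimethoxyphenol | C=CCc1cc(OC)c2c(c1)O[C@H](c1cc(OC)c(O)c(OC)c1)[C@@H](C)O2
A1 | alternative 1 | 2-(benzyloxy)-1,3-dimethoxy-5-[(E)-prop-1-en-1-yl]benzene | C/C=C/c1cc(OC)c(OCc2ccccc2)c(OC)c1
A2 | alternative 1 | (1S,2S)-1-[4-(benzyloxy)-3,5-dimethoxyphenyl]propane-1,2-diol | C[C@H](O)[C@@H](O)c1cc(OC)c(OCc2ccccc2)c(OC)c1
A3 | alternative 1 | 2-{[(1S,2R)-1-[4-(benzyloxy)-3,5-dimethoxyphenyl]-1-hydroxypropan-2-yl]oxy}-5-bromo-3-methoxybenzaldehyde | C[C@@H](Oc1c(C=O)cc(Br)cc1OC)[C@@H](O)c1cc(OC)c(OCc2ccccc2)c(OC)c1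
A4 | alternative 2 | (3R)-7-bromo-5-methoxy-3-methyl-2,3-dihydro-1,4-benzodioxin-2-one | C[C@H]1Oc2c(OC)cc(Br)cc2OC1=O
A5 | alternative 3 | 4-(7-bromo-5-methoxy-3-methyl-1,4-benzodioxin-2-yl)-2,6-dimethoxyphenol | CC1=C(c2cc(OC)c(O)c(OC)c2)Oc2cc(Br)cc(OC)c2O1
A6 | alternative 3 | 4-[(2S,3R)-7-bromo-5-methoxy-3-methyl-2,3-dihydro-1,4-benzodioxin-2-yl]-2,6-dimethoxyphenol | Brc1cc(OC)c2c(c1)O[C@@H](c1cc(OC)c(O)c(OC)c1)[C@@H](C)O2
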